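## Structural features

- Krausianone 2 is an isoflavone (3-aryl-4H-chromen-4-one). Ring A (C4a, C5–C8, C8a) is a phloroglucinol-type ring with 5-OH (hydrogen-bonded to C4=O), a prenyl group at C6, 7-OH and a free C8–H. Ring C is the γ-pyranone, and ring B is joined through the C3–C1′ bond.
- Ring B is a resorcinol-type ring. Its 2′-OH is free, and its 4′-O and C5′ are tied into a linearly fused 2,2-dimethyl-2H-pyran, so ring B is a 7-hydroxy-2,2-dimethyl-2H-chromen-6-yl group.
- There is no stereocentre and no stereogenic double bond; the molecule is achiral.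
- Fragile groups: the prenyl group between two phenols cyclises to chromans under acid. The chromene C=C is a p-oxygenated styrene, sensitive to acid, electrophiles, oxidants and hydrogenation. The γ-pyranone opens with hard nucleophiles. The 2′-OH sits next to C2 and can cyclise oxidatively.
- The real difficulty is regiochemical. On a preformed phloroglucinol ring a prenyl group must choose between C6, C8 and oxygen, and a chromone ring closure must choose between two ortho phenols. On ring B the pyran must be linear, not angular.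
- The key step exploits the contiguous C5(OH)–C6(prenyl)–C7(O)–C8(H) array on ring A, fused at C4a/C8a to the pyranone. This is the substitution pattern a vinylketene/siloxyalkyne benzannulation writes: C5 is the ketene carbonyl carbon, C6 and C7 are the two alkyne carbons, C8 is the former diazo carbon, and C4a=C8a is a C=C of a simple 4-pyranone.

## Logic of the disconnections

In one sentence: ring A is not taken from phloroglucinol but is grown onto the 4-pyranone 12 by a photochemical Wolff rearrangement/ketene–siloxyalkyne benzannulation with 15.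

**22 ⇒ 21.** The two O–Si bonds are cut. Silyl ethers are chosen because fluoride removes them without acid, so the prenyl group and the chromene are not put at risk. The forward step must be buffered so that the pyranone is not opened.

**21 ⇒ 20 + 7.** The C3–C1′ bond is cut. Both rings then arrive with their regiochemistry already fixed, and the sensitive chromene enters only two steps from the end. The forward cross-coupling must tolerate a free chelated 5-OH and an ortho-siloxy, electron-rich boronate.

**20 ⇒ 12 + 15 (key).** Four C–C bonds of ring A are cut: C8–C8a, C5–C6, C7–C8 and C4a–C5; C6=C7 is the alkyne of 15. Going forward, a transient C5–C8 bond in the four-membered ring of 17 is made and broken again. The cut is made here because it turns the C6/C8/O-prenyl problem into a matter of connectivity: the prenyl group is bonded to the carbon that must become C6 before the ring exists. The gain is a pentasubstituted, differentially protected benzo ring from a monocyclic pyranone and an acyclic alkyne. The forward step needs a ketene that reacts with the ynol ether faster than with anything else, and an electrocyclisation onto the one available pyranone CH.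

**12 ⇒ 10 ⇒ 9 ⇒ 8.** The CO–CHN2 bond, the oxidation level of the side-chain carbon and the O–S bond are cut in turn. This leads to the cheap pyranone 8, which already has the C3-oxygen (as a future cross-coupling handle) and the one-carbon branch in the right 1,4-relationship. The demand is chemoselective sulfonylation of the enolic OH over the primary alcohol.

**15 ⇒ 13.** The O–Si bond and the C≡C bond are cut (ester-to-ynolate homologation). The prenyl carbon chain is bought as the β,γ-unsaturated ester 13. The demand is that carbonyl addition outruns enolisation.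

**7 ⇒ 6 ⇒ 5 ⇒ 1 + 2.** The C–B bond, the O–Si bond, and then the pyran O1–C2 and C4–C3 bonds are cut. The halogen that marks C1′ and both oxygens are already in 1. The pyran closes onto the phenol ortho to the former aldehyde, so the linear fusion is fixed by the starting material and not by a selectivity.

## Other disconnections considered

**Alternative 1:** (the first that comes to mind) Cut C3–C1′ and take ring A from phloroglucinol.
- Forward: Suzuki coupling of 3-iodo-5,7-bis(methoxymethoxy)-6-(3-methylbut-2-en-1-yl)-4H-chromen-4-one A1 with 7. A1 would come from 1-[6-hydroxy-2,4-bis(methoxymethoxy)-3-(3-methylbut-2-en-1-yl)phenyl]ethanone A2 by enaminone formation and iodocyclisation.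
- Ground for rejection: the hard part is moved into A2. Base-mediated C-prenylation of a protected phloroacetophenone competes with O-prenylation and should place the prenyl group ortho to the free, chelated phenol. That phenol is the oxygen that becomes O1, so the 8-prenyl series is the natural outcome. A2 needs three similar phenols to be told apart. The final acetal removal would also put acid on a prenyl group flanked by two phenols.
- The chosen plan keeps the same reliable C3–C1′ coupling but settles C6 by construction.

**Alternative 2:** Cut C2 (one carbon) and the C4–C4a acyl bond.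
- Forward: Hoesch or Friedel–Crafts acylation of C-prenylphloroglucinol with the ring-B arylacetic unit to give the deoxybenzoin 2-(7-hydroxy-2,2-dimethyl-2H-chromen-6-yl)-1-[2,4,6-trihydroxy-3-(3-methylbut-2-en-1-yl)phenyl]ethanone A3, then formylation/cyclisation.
- Ground for rejection: the acylation needs Lewis or protic acid in the presence of the prenyl and chromene alkenes. A3 has two non-equivalent ortho phenols with no intrinsic bias, so 6- and 8-prenyl chromones are both expected. The 2′-OH is a third nucleophile for the formyl carbon (benzofuran formation). The protecting groups needed to fix all this make the route longer.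

**Alternative 3:** Form C3–C1′ by a biomimetic oxidative 1,2-aryl shift.
- Forward: the chalcone (E)-1-[2-hydroxy-4,6-bis(methoxymethoxy)phenyl]-3-[2,4-bis(methoxymethoxy)phenyl]prop-2-en-1-one A4 is treated with thallium(III) nitrate or a hypervalent iodine reagent in methanol, then cyclised to 2′-hydroxygenistein A5.
- Ground for rejection: the oxidant would attack a trisubstituted prenyl alkene and the chromene, so both would have to be added to A5 afterwards. There ring A (C6/C8/O) and ring B (C3′/C5′, linear/angular) each pose an unsolved regiochemical choice. This plan makes the easy bond elegantly and leaves the hard problem for the end.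

Key step: step 8

## Route

Remark (stereochemistry): the target is achiral, so "single enantiomer" requires no stereocontrol. The transient stereocentres in 3, 17 and 19 are racemic and disappear within the same step.

Remark (bookkeeping): a numbered compound on a Reactants line is not repeated under "Reagents that add atoms".

Step 1
Reactants: 1 5-bromo-2,4-dihydroxybenzaldehyde; 2 (2-methylprop-1-en-1-yl)magnesium bromide (3.5 equiv)
Product: 5 6-bromo-2,2-dimethyl-2H-chromen-7-ol, via racemic 1-(5-bromo-2,4-dihydroxyphenyl)-3-methylbut-2-en-1-ol 3 (not isolated), via (6Z)-4-bromo-3-hydroxy-6-(3-methylbut-2-en-1-ylidene)cyclohexa-2,4-dien-1-one 4 (not isolated)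
Conditions: THF, 0 °C → rt; aq. NH4Cl; then PPTS (cat.), PhMe, 50 °C
Reagents that add atoms: none
Why: Grignard addition to the magnesium phenoxide of the salicylaldehyde should give 3; this doubly hydroxy-activated benzylic allylic alcohol loses water to the vinyl o-quinone methide 4, which closes by oxa-6π-electrocyclisation onto the oxygen ortho to the former aldehyde, so the linear 6-bromo-7-hydroxy pattern follows from the substitution of 1.

Step 2
Reactants: 5 6-bromo-2,2-dimethyl-2H-chromen-7-ol
Product: 6 [(6-bromo-2,2-dimethyl-2H-chromen-7-yl)oxy]tri(propan-2-yl)silane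
Conditions: TIPSCl, imidazole, DMAP (cat.), DMF, rt → 40 °C
Reagents that add atoms: triisopropylsilyl chloride, CC(C)[Si](Cl)(C(C)C)C(C)C
Why: Standard silylation of a phenol; the bulky TIPS ether is chosen to survive the borylation and the cross-coupling and to leave with fluoride at the end.

Step 3
Reactants: 6 [(6-bromo-2,2-dimethyl-2H-chromen-7-yl)oxy]tri(propan-2-yl)silane
Product: 7 {[2,2-dimethyl-6-(4,4,5,5-tetramethyl-1,3,2-dioxaborolan-2-yl)-2H-chromen-7-yl]oxy}tri(propan-2-yl)silane
Conditions: B2pin2, Pd(OAc)2/SPhos (cat.), KOAc, 1,4-dioxane, 90 °C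
Reagents that add atoms: bis(pinacolato)diboron, CC1(C)OB(OC1(C)C)B1OC(C)(C)C(C)(C)O1
Why: Miyaura borylation of an aryl bromide; it avoids an ortho-lithiated aryl silyl ether (which could undergo O→C silyl migration), and KOAc leaves the silyl ether and the chromene untouched.

Step 4
Reactants: 8 kojic acid (5-hydroxy-2-(hydroxymethyl)-4H-pyran-4-one)
Product: 9 6-(hydroxymethyl)-4-oxo-4H-pyran-3-yl trifluoromethanesulfonate
Conditions: PhNTf2, Et3N, DMF, 0 °C → rt
Reagents that add atoms: N-phenylbis(trifluoromethanesulfonimide), O=S(=O)(N(c1ccccc1)S(=O)(=O)C(F)(F)F)C(F)(F)F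
Why: The enolic 5-OH (far more acidic than the primary alcohol) is deprotonated selectively and sulfonylated by the mild triflyl-transfer reagent, giving the enol triflate that later serves as the C3 cross-coupling handle.

Step 5
Reactants: 9 6-(hydroxymethyl)-4-oxo-4H-pyran-3-yl trifluoromethanesulfonate
Product: 10 4-oxo-5-(trifluoromethanesulfonyloxy)-4H-pyran-2-carboxylic acid
Conditions: CrO3, H2SO4, H2O, acetone, 0 °C → rt
Reagents that add atoms: water, O
Why: Jones oxidation of the primary alcohol through the aldehyde hydrate to the acid, as for O-protected kojic acids; the pyranone and the enol triflate are stable to aqueous acid.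

Step 6
Reactants: 10 4-oxo-5-(trifluoromethanesulfonyloxy)-4H-pyran-2-carboxylic acid
Product: 12 6-(2-diazoacetyl)-4-oxo-4H-pyran-3-yl trifluoromethanesulfonate, via 4-oxo-5-(trifluoromethanesulfonyloxy)-4H-pyran-2-carbonyl chloride 11 (not isolated)
Conditions: (COCl)2, DMF (cat.), CH2Cl2, 0 °C → rt, evaporate; then CH2N2 (3 equiv), Et2O/THF, 0 °C
Reagents that add atoms: diazomethane, C=[N+]=[N-]; oxalyl chloride, O=C(Cl)C(Cl)=O (its chlorine is present only in 11)
Why: Acylation of diazomethane by an acid chloride (first stage of the Arndt–Eistert sequence); it is fast at 0 °C, a second equivalent of diazomethane takes up the HCl, and a short contact time keeps dipolar addition to the pyranone C=C from competing.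

Step 7
Reactants: 13 ethyl 4-methylpent-3-enoate
Product: 15 [(5-methylhex-4-en-1-yn-1-yl)oxy]tri(propan-2-yl)silane, via lithium 5-methylhex-4-en-1-yn-1-olate 14 (not isolated)
Conditions: CH2Br2, LiTMP, THF, −78 °C; then n-BuLi, −78 °C → rt; then TIPSCl, −78 °C → rt
Reagents that add atoms: dibromomethane, BrCBr; triisopropylsilyl chloride, CC(C)[Si](Cl)(C(C)C)C(C)C
Why: Kowalski ester homologation: dibromomethyllithium adds to the ester, bromine–lithium exchange on the resulting dibromo enolate triggers a 1,2-shift of the 3-methylbut-2-enyl group to give ynolate 14, and the bulky silyl chloride silylates on oxygen to give the siloxyalkyne.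

Step 8
Reactants: 12 6-(2-diazoacetyl)-4-oxo-4H-pyran-3-yl trifluoromethanesulfonate; 15 [(5-methylhex-4-en-1-yn-1-yl)oxy]tri(propan-2-yl)silane (1.5 equiv)
Product: 20 5-hydroxy-6-(3-methylbut-2-en-1-yl)-4-oxo-7-[(triisopropylsilyl)oxy]-4H-chromen-3-yl trifluoromethanesulfonate, via 4-oxo-6-(2-oxoethenyl)-4H-pyran-3-yl trifluoromethanesulfonate 16 (not isolated), via racemic 6-[3-(3-methylbut-2-en-1-yl)-4-oxo-2-(triisopropylsilyloxy)cyclobut-2-en-1-yl]-4-oxo-4H-pyran-3-yl trifluoromethanesulfonate 17 (not isolated), via 6-[(1E)-3-(3-methylbut-2-en-1-yl)-4-oxo-2-(triisopropylsilyloxy)buta-1,3-dien-1-yl]-4-oxo-4H-pyran-3-yl trifluoromethanesulfonate 18 (not isolated), via racemic 6-(3-methylbut-2-en-1-yl)-4,5-dioxo-7-(triisopropylsilyloxy)-4a,5-dihydro-4H-chromen-3-yl trifluoromethanesulfonate 19 (not isolated)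
Conditions: hν (420–450 nm LED, Pyrex), ClCH2CH2Cl, rt, until N2 evolution ends; then 80 °C
Reagents that add atoms: none
Why: Light expels N2 from 12 and the pyranonyl group shifts to the carbene carbon (Wolff rearrangement) to give the electron-poor vinylketene 16; the closest known reaction type is the photochemical aromatic annulation of unsaturated α-diazo ketones with siloxyalkynes (Danheiser benzannulation), applied here to a 4-pyranone. Ketene 16 adds to 15 in a polar [2+2] in which the nucleophilic, prenyl-bearing alkyne carbon bonds to the ketene carbonyl carbon, so that 17 has the prenyl group next to C=O and the siloxy group next to the pyranonyl-bearing carbon. The four-membered ring of 17 is closed by this [2+2] and is not part of the target; it reopens by 4π-electrocyclic cleavage (light or 80 °C) of the bond that was the ketene C=C to give 18, where only the isomer with the pyranone rotated inward can react on, and outward opening is reversible at 80 °C. Ring A is closed by thermal disrotatory 6π-electrocyclisation of 18 between the ketene carbon and C5–H of the pyranone, and enolisation of 19, driven by aromaticity and the chelate to C4=O, gives 20. No stereocentre remains, since the sp3 centres of 17 and 19 are racemic and are destroyed in the same flask. The selectivity required is regiochemical and is fixed by connectivity: the former C=O carbon becomes C5–OH, the alkyne carbons become C6 (prenyl) and C7 (OTIPS), the diazo carbon becomes C8–H, and the only CH beside the ketene-bearing pyranone carbon is the one that becomes C4a, so neither an 8-prenyl nor an O-prenyl isomer can form. Chemoselectivity rests on the much higher nucleophilicity of the ynol ether compared with the trisubstituted alkene and on visible light, which the triflate and the chromone product do not absorb.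

Step 9
Reactants: 20 5-hydroxy-6-(3-methylbut-2-en-1-yl)-4-oxo-7-[(triisopropylsilyl)oxy]-4H-chromen-3-yl trifluoromethanesulfonate; 7 {[2,2-dimethyl-6-(4,4,5,5-tetramethyl-1,3,2-dioxaborolan-2-yl)-2H-chromen-7-yl]oxy}tri(propan-2-yl)silane (1.3 equiv)
Product: 21 3-{2,2-dimethyl-7-[(triisopropylsilyl)oxy]-2H-chromen-6-yl}-5-hydroxy-6-(3-methylbut-2-en-1-yl)-7-[(triisopropylsilyl)oxy]-4H-chromen-4-one
Conditions: SPhos Pd G3 (cat.), K3PO4, THF/H2O (10:1), 45 °C
Reagents that add atoms: none
Why: Suzuki–Miyaura coupling of a chromon-3-yl (enol) triflate with an arylboronate; a bulky biarylphosphine allows a low temperature, which limits protodeboronation of the electron-rich ortho-siloxy boronate, and any partial loss of a silyl group is harmless because step 10 removes both.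

Step 10
Reactants: 21 3-{2,2-dimethyl-7-[(triisopropylsilyl)oxy]-2H-chromen-6-yl}-5-hydroxy-6-(3-methylbut-2-en-1-yl)-7-[(triisopropylsilyl)oxy]-4H-chromen-4-one
Product: 22 krausianone 2, 5,7-dihydroxy-3-(7-hydroxy-2,2-dimethyl-2H-chromen-6-yl)-6-(3-methylbut-2-en-1-yl)-4H-chromen-4-one
Conditions: TBAF, AcOH (1:1, 2.5 equiv), THF, 0 °C → rt
Reagents that add atoms: none
Why: Fluoride cleaves both aryl silyl ethers; the acetic acid buffer keeps the medium from becoming basic enough to open the pyranone and is far too weak to cyclise the prenyl group or protonate the chromene.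

## Compound list

1 | 5-bromo-2,4-dihydroxybenzaldehyde | O=Cc1cc(Br)c(O)cc1O | starting material
2 | (2-methylprop-1-en-1-yl)magnesium bromide | CC(C)=C[Mg]Br | starting material
3 | racemic 1-(5-bromo-2,4-dihydroxyphenyl)-3-methylbut-2-en-1-ol | CC(C)=CC(O)c1cc(Br)c(O)cc1O | intermediate
4 | (6Z)-4-bromo-3-hydroxy-6-(3-methylbut-2-en-1-ylidene)cyclohexa-2,4-dien-1-one | CC(C)=C/C=C1\C(=O)C=C(O)C(Br)=C1 | intermediate
5 | 6-bromo-2,2-dimethyl-2H-chromen-7-ol | CC1(C)C=Cc2cc(Br)c(O)cc2O1 | intermediate
6 | [(6-bromo-2,2-dimethyl-2H-chromen-7-yl)oxy]tri(propan-2-yl)silane | CC1(C)C=Cc2cc(Br)c(O[Si](C(C)C)(C(C)C)C(C)C)cc2O1 | intermediate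
7 | {[2,2-dimethyl-6-(4,4,5,5-tetramethyl-1,3,2-dioxaborolan-2-yl)-2H-chromen-7-yl]oxy}tri(propan-2-yl)silane | CC1(C)C=Cc2cc(B3OC(C)(C)C(C)(C)O3)c(O[Si](C(C)C)(C(C)C)C(C)C)cc2O1 | intermediate
8 | kojic acid, 5-hydroxy-2-(hydroxymethyl)-4H-pyran-4-one | OCc1cc(=O)c(O)co1 | starting material
9 | 6-(hydroxymethyl)-4-oxo-4H-pyran-3-yl trifluoromethanesulfonate | OCc1cc(=O)c(OS(=O)(=O)C(F)(F)F)co1 | intermediate
10 | 4-oxo-5-(trifluoromethanesulfonyloxy)-4H-pyran-2-carboxylic acid | OC(=O)c1cc(=O)c(OS(=O)(=O)C(F)(F)F)co1 | intermediate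
11 | 4-oxo-5-(trifluoromethanesulfonyloxy)-4H-pyran-2-carbonyl chloride | O=C(Cl)c1cc(=O)c(OS(=O)(=O)C(F)(F)F)co1 | intermediate
12 | 6-(2-diazoacetyl)-4-oxo-4H-pyran-3-yl trifluoromethanesulfonate | [N-]=[N+]=CC(=O)c1cc(=O)c(OS(=O)(=O)C(F)(F)F)co1 | intermediate
13 | ethyl 4-methylpent-3-enoate | CCOC(=O)CC=C(C)C | starting material
14 | lithium 5-methylhex-4-en-1-yn-1-olate | [Li+].[O-]C#CCC=C(C)C | intermediate
15 | [(5-methylhex-4-en-1-yn-1-yl)oxy]tri(propan-2-yl)silane | CC(C)=CCC#CO[Si](C(C)C)(C(C)C)C(C)C | intermediate
16 | 4-oxo-6-(2-oxoethenyl)-4H-pyran-3-yl trifluoromethanesulfonate | O=C=Cc1cc(=O)c(OS(=O)(=O)C(F)(F)F)co1 | intermediate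
17 | racemic 6-[3-(3-methylbut-2-en-1-yl)-4-oxo-2-(triisopropylsilyloxy)cyclobut-2-en-1-yl]-4-oxo-4H-pyran-3-yl trifluoromethanesulfonate | O=C1C(CC=C(C)C)=C(O[Si](C(C)C)(C(C)C)C(C)C)C1c1cc(=O)c(OS(=O)(=O)C(F)(F)F)co1 | intermediate
18 | 6-[(1E)-3-(3-methylbut-2-en-1-yl)-4-oxo-2-(triisopropylsilyloxy)buta-1,3-dien-1-yl]-4-oxo-4H-pyran-3-yl trifluoromethanesulfonate (ketene-bearing carbon and pyranone cis) | O=C=C(CC=C(C)C)/C(O[Si](C(C)C)(C(C)C)C(C)C)=C\c1cc(=O)c(OS(=O)(=O)C(F)(F)F)co1 | intermediate
19 | racemic 6-(3-methylbut-2-en-1-yl)-4,5-dioxo-7-(triisopropylsilyloxy)-4a,5-dihydro-4H-chromen-3-yl trifluoromethanesulfonate | O=C1C(CC=C(C)C)=C(O[Si](C(C)C)(C(C)C)C(C)C)C=C2OC=C(OS(=O)(=O)C(F)(F)F)C(=O)C12 | intermediate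
20 | 5-hydroxy-6-(3-methylbut-2-en-1-yl)-4-oxo-7-[(triisopropylsilyl)oxy]-4H-chromen-3-yl trifluoromethanesulfonate | CC(C)=CCc1c(O[Si](C(C)C)(C(C)C)C(C)C)cc2occ(OS(=O)(=O)C(F)(F)F)c(=O)c2c1O | intermediate
21 | 3-{2,2-dimethyl-7-[(triisopropylsilyl)oxy]-2H-chromen-6-yl}-5-hydroxy-6-(3-methylbut-2-en-1-yl)-7-[(triisopropylsilyl)oxy]-4H-chromen-4-one | CC(C)=CCc1c(O[Si](C(C)C)(C(C)C)C(C)C)cc2occ(-c3cc4c(cc3O[Si](C(C)C)(C(C)C)C(C)C)OC(C)(C)C=C4)c(=O)c2c1O | intermediate
22 | krausianone 2, 5,7-dihydroxy-3-(7-hydroxy-2,2-dimethyl-2H-chromen-6-yl)-6-(3-methylbut-2-en-1-yl)-4H-chromen-4-one | CC(C)=CCc1c(O)cc2occ(-c3cc4c(cc3O)OC(C)(C)C=C4)c(=O)c2c1O | target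

## Step count and risk

Total steps: 10. Longest linear sequence: 6 (steps 4, 5, 6, 8, 9, 10 from 8). The other branches are steps 1–3 and step 7.

**Step 8 (key step).**
- What may go wrong: the photogenerated ketene is consumed before the [2+2] (dimerisation, acylation of the phenol being formed). The cyclobutenone may open mainly with outward rotation of the pyranone, so that the electrocyclisation stalls. Prolonged irradiation may degrade the diazo ketone or the triflate.
- Fallback (thermal, stepwise generation of the same ketene; sets out from 12, returns at 17):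
  - Silver(I)-catalysed Wolff rearrangement of 12 in aqueous dioxane (PhCO2Ag, Et3N) should give the homologous acid 2-[4-oxo-5-(trifluoromethanesulfonyloxy)-4H-pyran-2-yl]acetic acid F1.
  - Oxalyl chloride converts it to 2-[4-oxo-5-(trifluoromethanesulfonyloxy)-4H-pyran-2-yl]acetyl chloride F2.
  - Slow addition of F2 to Et3N and 15 in CH2Cl2 at 0 °C generates the ketene in low stationary concentration and should give cyclobutenone 17, which is isolated in this variant.
  - Heating 17 in toluene at 80–110 °C gives 20 by the same 4π/6π sequence.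

**Step 7.**
- What may go wrong: deprotonation of the acidic α-CH2 of the β,γ-unsaturated ester by the lithium amide or the carbenoid competes with carbonyl addition, and the double bond then moves into conjugation.
- Fallback (ynolate by oxidation of an acetylide; sets out from 13, returns at 14):
  - DIBAL-H at −78 °C reduces 13 to 4-methylpent-3-enal F3.
  - CBr4/PPh3 gives 1,1-dibromo-5-methylhexa-1,4-diene F4.
  - n-BuLi (2 equiv) gives (5-methylhex-4-en-1-yn-1-yl)lithium F5.
  - Oxidation of F5 with lithium tert-butyl peroxide (t-BuOOH, LiHMDS) gives ynolate 14, which is silylated with TIPSOTf to 15.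

**Step 9.**
- What may go wrong: protodeboronation of the electron-rich, ortho-siloxy boronate and hydrolytic S–O cleavage of the triflate next to the phenoxide formed from the 5-OH, both faster than a hindered transmetalation.
- Fallback (join ring B before ring A is built; sets out from 7 and 9, returns at 21):
  - Suzuki coupling of 7 with the unhindered, non-phenolic triflate 9 gives 5-{2,2-dimethyl-7-[(triisopropylsilyl)oxy]-2H-chromen-6-yl}-2-(hydroxymethyl)-4H-pyran-4-one F6.
  - MnO2 gives 5-{2,2-dimethyl-7-[(triisopropylsilyl)oxy]-2H-chromen-6-yl}-4-oxo-4H-pyran-2-carbaldehyde F7.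
  - Pinnick oxidation (NaClO2, NaH2PO4, 2-methylbut-2-ene) gives 5-{2,2-dimethyl-7-[(triisopropylsilyl)oxy]-2H-chromen-6-yl}-4-oxo-4H-pyran-2-carboxylic acid F8.
  - Isobutyl chloroformate/N-methylmorpholine, then diazomethane, gives 2-(2-diazoacetyl)-5-{2,2-dimethyl-7-[(triisopropylsilyl)oxy]-2H-chromen-6-yl}-4H-pyran-4-one F9.
  - The benzannulation of F9 with 15 under the conditions of step 8 gives 21 directly. Visible light is then essential, because the chromene would ring-open under UV.

**Step 1.**
- What may go wrong: conjugate addition of a further Grignard equivalent to an o-quinone methide formed early from the magnesium alkoxide, and acid-induced oligomerisation of the p-hydroxystyrene-type chromene during the dehydration.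
- Fallback (aldol route to a tertiary carbinol; sets out from 1, returns at 5):
  - Claisen–Schmidt condensation of 1 with acetone (aq. NaOH) gives (E)-4-(5-bromo-2,4-dihydroxyphenyl)but-3-en-2-one F10.
  - Excess MeMgBr gives (E)-4-(5-bromo-2,4-dihydroxyphenyl)-2-methylbut-3-en-2-ol F11.
  - Gentle warming with catalytic PPTS ionises F11 to the same delocalised cation/quinone methide and closes it to 5.

## Further compounds

F1 | step 8 | 2-[4-oxo-5-(trifluoromethanesulfonyloxy)-4H-pyran-2-yl]acetic acid | OC(=O)Cc1cc(=O)c(OS(=O)(=O)C(F)(F)F)co1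
F2 | step 8 | 2-[4-oxo-5-(trifluoromethanesulfonyloxy)-4H-pyran-2-yl]acetyl chloride | O=C(Cl)Cc1cc(=O)c(OS(=O)(=O)C(F)(F)F)co1
F3 | step 7 | 4-methylpent-3-enal | CC(C)=CCC=O
F4 | step 7 | 1,1-dibromo-5-methylhexa-1,4-diene | CC(C)=CCC=C(Br)Br
F5 | step 7 | (5-methylhex-4-en-1-yn-1-yl)lithium | [Li]C#CCC=C(C)C
F6 | step 9 | 5-{2,2-dimethyl-7-[(triisopropylsilyl)oxy]-2H-chromen-6-yl}-2-(hydroxymethyl)-4H-pyran-4-one | OCc1cc(=O)c(-c2cc3c(cc2O[Si](C(C)C)(C(C)C)C(C)C)OC(C)(C)C=C3)co1
F7 | step 9 | 5-{2,2-dimethyl-7-[(triisopropylsilyl)oxy]-2H-chromen-6-yl}-4-oxo-4H-pyran-2-carbaldehyde | O=Cc1cc(=O)c(-c2cc3c(cc2O[Si](C(C)C)(C(C)C)C(C)C)OC(C)(C)C=C3)co1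
F8 | step 9 | 5-{2,2-dimethyl-7-[(triisopropylsilyl)oxy]-2H-chromen-6-yl}-4-oxo-4H-pyran-2-carboxylic acid | OC(=O)c1cc(=O)c(-c2cc3c(cc2O[Si](C(C)C)(C(C)C)C(C)C)OC(C)(C)C=C3)co1
F9 | step 9 | 2-(2-diazoacetyl)-5-{2,2-dimethyl-7-[(triisopropylsilyl)oxy]-2H-chromen-6-yl}-4H-pyran-4-one | [N-]=[N+]=CC(=O)c1cc(=O)c(-c2cc3c(cc2O[Si](C(C)C)(C(C)C)C(C)C)OC(C)(C)C=C3)co1
F10 | step 1 | (E)-4-(5-bromo-2,4-dihydroxyphenyl)but-3-en-2-one | CC(=O)/C=C/c1cc(Br)c(O)cc1O
F11 | step 1 | (E)-4-(5-bromo-2,4-dihydroxyphenyl)-2-methylbut-3-en-2-ol | CC(C)(O)/C=C/c1cc(Br)c(O)cc1O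
A1 | alternative 1 | 3-iodo-5,7-bis(methoxymethoxy)-6-(3-methylbut-2-en-1-yl)-4H-chromen-4-one | CC(C)=CCc1c(OCOC)cc2occ(I)c(=O)c2c1OCOC
A2 | alternative 1 | 1-[6-hydroxy-2,4-bis(methoxymethoxy)-3-(3-methylbut-2-en-1-yl)phenyl]ethanone | CC(=O)c1c(O)cc(OCOC)c(CC=C(C)C)c1OCOC
A3 | alternative 2 | 2-(7-hydroxy-2,2-dimethyl-2H-chromen-6-yl)-1-[2,4,6-trihydroxy-3-(3-methylbut-2-en-1-yl)phenyl]ethanone | CC(C)=CCc1c(O)cc(O)c(C(=O)Cc2cc3c(cc2O)OC(C)(C)C=C3)c1O
A4 | alternative 3 | (E)-1-[2-hydroxy-4,6-bis(methoxymethoxy)phenyl]-3-[2,4-bis(methoxymethoxy)phenyl]prop-2-en-1-one | COCOc1ccc(/C=C/C(=O)c2c(O)cc(OCOC)cc2OCOC)c(OCOC)c1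
A5 | alternative 3 | 2′-hydroxygenistein, 3-(2,4-dihydroxyphenyl)-5,7-dihydroxy-4H-chromen-4-one | Oc1ccc(-c2coc3cc(O)cc(O)c3c2=O)c(O)c1
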